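(The readings come from a simulation from invented constants, and the scatter is random.)

A single-handed catalyst that takes one substrate faster cannot hold its product excess level as conversion climbs unless that substrate is refilled, for otherwise c(left-handed substrate) falls behind c(right-handed substrate) and the split drifts towards even. The two earlier runs are your test, and their charges of racemization catalyst, 27 µM and 62 µM, bracket the 41 µM of the new flask.

in all of them: left-handed substrate 41 mM; right-handed substrate 41 mM; reagent 123 mM; free catalyst 0.82 mM

| run | racemization catalyst | remark | time |
|---|---|---|---|
| Saturday's | 27 µM | run made earlier |  |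
| Wednesday's | 62 µM | run made earlier |  |
| flask | 41 µM |  | 2.0 min |

| run | time / s | left-handed product / % | right-handed product / % |
|---|---|---|---|
| Saturday's | 15.0 | 15.6 | 10.0 |
| Saturday's | 30.0 | 25.1 | 15.3 |
| Saturday's | 50.0 | 32.5 | 21.1 |
| Saturday's | 60.0 | 35.4 | 22.4 |
| Saturday's | 80.0 | 39.6 | 25.4 |
| Saturday's | 90.0 | 41.2 | 26.6 |
| Saturday's | 120 | 46.3 | 29.5 |
| Wednesday's | 15.0 | 16.6 | 11.2 |
| Wednesday's | 30.0 | 24.9 | 15.4 |
| Wednesday's | 50.0 | 32.6 | 19.7 |
| Wednesday's | 60.0 | 35.7 | 21.7 |
| Wednesday's | 80.0 | 40.9 | 25.6 |
| Wednesday's | 90.0 | 41.9 | 26.1 |
| Wednesday's | 120 | 46.6 | 29.5 |

(each reading ± 0.5 percentage points)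

- free catalyst is single-handed; left-handed substrate and right-handed substrate are mirror images of each other, charged as a racemate, each of them at the stated concentration
- the analysis behind the earlier runs scatters by 0.5 percentage points, standard deviation
- an excess is below zero if the other one leads

- left-handed product and right-handed product together, in percent of the left-handed substrate and right-handed substrate charged together, at 2.0 min
- excess of left-handed product over right-handed product in the product at 2.0 min
- whether the exchange between left-handed substrate and right-handed substrate keeps pace with the reaction: how far the product's excess at 2.0 min gets from its value without exchange to its value with instant exchange (above 80 % keeps pace, below 20 % hardly takes part, else lags behind)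

Pooled over both runs, left-handed product over right-handed product reads 1.52 at the first reading and 1.57 at the last, so carry that last reading as the split, the ratio of the two products at one moment, which serves as the selectivity factor while exchange keeps pace. The excess is the split minus one over the split plus one, 22.3 %, and since 2.0 min is the time of the last reading, my reckoning for the new flask is that excess, a total near the mean of the two last totals, 75.9 %, and exchange keeping pace.

The forecast gives 76 % (74.8 % to 77.2 %), 22.4 % (21 % to 23.8 %) and "keeps pace", on this ground: “Instead it stays at the instant-exchange value, so exchange keeps pace.”

The new flask gives 75.9 %, 22.1 % and "keeps pace", 86 % of the way to instant exchange.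

    reagent + free catalyst + right-handed substrate → free catalyst + right-handed product (k = 235 L² mol⁻² s⁻¹)
    left-handed substrate + racemization catalyst ⇌ right-handed substrate + racemization catalyst, rate k2*[racemization catalyst]*[left-handed substrate] forward; the back reaction follows from the equilibrium constant (k = 8260 L mol⁻¹ s⁻¹)
    racemization catalyst ⇌ dormant form (K = 13.0, k = 0.0483 s⁻¹)
    reagent + free catalyst + left-handed substrate → free catalyst + left-handed product (k = 382 L² mol⁻² s⁻¹)
    2 free catalyst ⇌ resting dimer (K = 861 L mol⁻¹, k = 49.2 L mol⁻¹ s⁻¹)

That pace holds even though, at 2.00 min, the new flask keeps 7.32 % of its racemization catalyst working and 92.7 % as dormant form, which the split does not show. The split turns 75.9 % into 46.4 % left-handed product, and the new flask holds 46.4 %. A neighbour flask charged with 49 mM of reagent, its other charges and its time held, reaches 39.6 %, less than the low end 74.8 % of the forecast's range, at excess 23.2 %; the split gives 24.2 % left-handed product there, and that neighbour flask holds 24.4 %.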